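(Readings and results are simulated for an exercise.)

One constant carries this flask. I follow a single Sub molecule: if its chance of turning into Prd stays the same minute after minute, the share of Sub left after a time is exp(−pace × time), whatever the charge.

| setting | ochre | teal | green | blue |
|---|---|---|---|---|
| Sub | 0.0500 M | 0.0300 M | 0.0250 M | 0.0250 M |
| Cat | 0.00100 M | 0.00100 M | 0.00100 M | 0.00200 M |
| time |  |  |  | 6.6 min |

| run | time / min | [Sub] / M |
|---|---|---|
| ochre run | 0.26 | 0.0491 |
| ochre run | 0.50 | 0.0478 |
| ochre run | 0.96 | 0.0461 |
| ochre run | 1.8 | 0.0425 |
| ochre run | 3.5 | 0.0367 |
| ochre run | 6.6 | 0.0276 |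
| teal run | 0.26 | 0.0291 |
| teal run | 0.50 | 0.0291 |
| teal run | 0.96 | 0.0275 |
| teal run | 1.8 | 0.0258 |
| teal run | 3.5 | 0.0211 |
| teal run | 6.6 | 0.0164 |
| green run | 0.26 | 0.0248 |
| green run | 0.50 | 0.0233 |
| green run | 0.96 | 0.0232 |
| green run | 1.8 | 0.0205 |
| green run | 3.5 | 0.0183 |
| green run | 6.6 | 0.0146 |

(standard deviation of a reading: 4 × 10⁻⁴ M)

- Overall: Sub -> Prd, with Cat as catalyst.
- Constant volume, constant temperature.
- An order is taken over about fifteen percent of the charge, up and down.

1. the power of [Sub] that the first rate follows, about the charge of the ochre run; measure it at two percent of Sub made into Prd (one fixed amount of Prd, the same in the runs compared)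
2. the teal run starts with 0.0200 M less of Sub than the ochre run, and with no Prd. Compared where both hold the same amount of Sub, once fifteen percent of what the teal run was charged with has turned into Prd, is the teal run faster, slower or alike (within a tenth)?
3. Sub in the blue run at 6.6 min, as a share of the Sub charged

In the ochre run, the logarithm of charge over last reading, divided by that time, gives 0.0900 min⁻¹. I call this the pace, the chance per minute that one Sub molecule turns into Prd, the usual pseudo-first-order constant. Ochre already gives 0.0903 min⁻¹ at 1.8 min, so the pace holds as Prd builds up. The teal run gives 0.0915 min⁻¹ and the green run 0.0815 min⁻¹, so the pace holds across charges too. I therefore take the order in Sub as 1 and teal as alike to ochre.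

The blue run has green's Sub charge and twice the Cat, and no earlier run varies Cat. Before I fix a number for blue, I ask what each input can do to its share at 6.6 min. The scatter of one reading is 1.60% of the green charge. The gap between the teal and green paces shifts the share by 3.7 percentage points. The factor by which doubled Cat raises the pace is another matter. At factor one the share is 55.2%, and at factor two it is 30.5%, a shift of 25 points, far larger than the gap between the paces. That factor is the number to know, and the runs do not give it, so I commit to the bracket between those two shares.

The forecast, where I keep a bracket, gives order 1, alike and a single 33%, saying: “No run tests the order in Cat, so I assume first order”.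

The flask gives order 1.0, alike and 49.4%.

    Cat + Sub → Prd + Cat (113.4 L mol⁻¹ min⁻¹)
    2 Cat ⇌ Cat2, settled at all times (3360 L mol⁻¹)
    Sub → Prd (0.05298 min⁻¹)

The ochre pace puts the time for Prd to reach half of the green charge at 7.70 min, and the green run stores 7.78 min. Blue's share gives a pace of 0.107 min⁻¹, which is 1.19 times the ochre pace for twice the Cat. The reasons are the tying up of two Cat as Cat2 and the conversion of Sub into Prd without Cat: the apparent order in Cat early in the ochre run is 0.24, and it is 0.68 without Cat2 and 0.59 without that Cat-free step. Without Cat2 the blue run holds 15.8% of its Sub at 6.6 min, not 49.4%.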